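A direct plan would make each five-oxygen ring (rings B and D) from 6-fluoro-2,3,4-trimethoxybenzaldehyde (A1), obtained by lithiation and formylation of the fluoroarene. SNAr by a 2,6-dimethoxyphenoxide (ring A or ring C) would give a diaryl ether aldehyde such as A2, and a Dakin oxidation would turn its formyl group into the hydroxyl group of phenol A3. Copper-catalysed Ullmann couplings would join such phenols to aryl bromides up to the hexadecamethyl ether A4, and BBr3 would free the sixteen hydroxyl groups.
Its weakest steps would be: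
- The formylation that makes A1, together with the two Dakin oxidations: one carbon is put on only to be cut out again by a peracid. These are three operations that build nothing of the target, and the second oxidation exposes a four-ring, very electron-rich polyether to mCPBA.
- The SNAr that forms the A–O–B and C–O–D bonds: a doubly flanked phenoxide must attack, at 110 °C, a ring that carries three methoxy donors (one para to fluorine) and a single activating formyl group. This is needed twice.

**Retrosynthetic overview**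
Rings are lettered A to F from the 2,4,6-trihydroxyphenoxy end; in rings B and D the atoms are B1/D1 (oxygen to ring A/ring C), B2/D2 (C–H), B3–B5/D3–D5 (C–OH) and B6/D6 (oxygen to ring C/ring E).
Key disconnection: rings B and D are not taken from an arene but built by a Moore rearrangement. The C4O4 core of diethyl squarate becomes B3–B6 (D3–D6) with all four oxygens, and the two carbons of an aryl (Z)-2-bromovinyl ether become B2–H and B1–O–ring A (D2–H and D1–O–ring C).
One boronate phenol supplies rings A, C and E. Its bromovinyl ether is made once (a single generation of bromoethyne), then methoxylated at boron for ring A or coupled through boron to the B6 hydroxyl for ring C.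
Order of ring formation: ring B closed on the ring A vinyl ether, ring C attached by Chan–Lam coupling, ring D closed, rings E–F attached as one boronate, dealkylation.
The hindered A–O–B and C–O–D bonds are never made by arylation: the ring grows around the vinyl ether and appears with only its B6/D6 hydroxyl free, so no carbon is added and removed, and neither a peracid nor an SNAr is needed.
Key step: step 3

Remark: the cyclobutenone adducts are assumed to survive an aqueous work-up and to be carried crude into the thermolysis.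

Step 1
Reactants: 1 2,6-dimethoxy-4-(4,4,5,5-tetramethyl-1,3,2-dioxaborolan-2-yl)phenol; 2 1,2-dibromoethene (mixture of E and Z)
Product: 4 2-{4-[(Z)-2-bromoethenyloxy]-3,5-dimethoxyphenyl}-4,4,5,5-tetramethyl-1,3,2-dioxaborolane, via bromoethyne 3 (not isolated)
Conditions: 2 (3 equiv), Cs2CO3 (2.5 equiv), dry DMF, 60 °C, Ar
Reagents that add atoms: none
Why: Base-induced dehydrobromination of 2 gives bromoethyne in the flask, and the phenoxide adds to its unsubstituted carbon in an anti sense (nucleophilic addition to a haloalkyne), which places oxygen and bromine cis (Z); the addition is little affected by the two ortho methoxy groups, the excess of 2 should suppress a second addition, and the pinacol boronate should tolerate anhydrous carbonate as it does in ordinary O-alkylations of this phenol.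

Step 2
Reactants: 4 2-{4-[(Z)-2-bromoethenyloxy]-3,5-dimethoxyphenyl}-4,4,5,5-tetramethyl-1,3,2-dioxaborolane
Product: 5 2-[(Z)-2-bromoethenyloxy]-1,3,5-trimethoxybenzene
Conditions: Cu(OAc)2 (0.5 equiv, divalent copper regenerated by O2), DMAP (2 equiv), 4 Å MS, MeOH/CH2Cl2 (1:1), O2 (1 atm), 40 °C
Reagents that add atoms: methanol, CO
Why: Chan–Lam etherification with an aliphatic alcohol, in which the aryl group passes from boron to divalent copper, methoxide binds, and the aryl copper methoxide eliminates the aryl methyl ether once oxidised to trivalent copper; methanol as co-solvent exchanges the pinacol ester for a more reactive methyl boronate and outcompetes traces of water, and the (Z)-bromovinyl ether is inert to divalent copper and DMAP at this temperature.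

Step 3
Reactants: 5 2-[(Z)-2-bromoethenyloxy]-1,3,5-trimethoxybenzene; 6 diethyl squarate (3,4-diethoxycyclobut-3-ene-1,2-dione)
Product: 11 2,3-diethoxy-4-methoxy-6-(2,4,6-trimethoxyphenoxy)phenol (rings A–B), via vinyllithium 7 (not isolated), via lithium alkoxide 8 (not isolated), via cyclobutenone 9 (not isolated), via dienylketene 10 (not isolated)
Conditions: t-BuLi (2.05 equiv), THF/Et2O, −78 °C; cannulated into 6 (1.2 equiv), −78 °C; MeOTf (1.5 equiv), −78 to 0 °C; aq. NaHCO3 work-up; crude 9 in degassed p-xylene, 135 °C, Ar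
Reagents that add atoms: methyl trifluoromethanesulfonate (MeOTf), COS(=O)(=O)C(F)(F)F
Why: Bromine–lithium exchange gives the (Z)-2-aryloxyvinyllithium 7, which is held by internal O–Li coordination and has no anti arrangement for loss of lithium aryloxide, and it adds 1,2 to one carbonyl group of 6 (bond B2–B3), after which the alkoxide 8 is methylated to 9. On heating, the cyclobutenone should open by a conrotatory 4π electrocyclic reaction in which the 4-methoxy group turns outward and the alkenyl group inward, so that in dienylketene 10 the vinyl ether terminus lies next to the ketene carbon; a 6π electrocyclization then closes ring B through bond B6–B1, and enolization gives the phenol. The closest known reaction type is the Moore rearrangement of 4-alkenyl-4-alkoxycyclobutenones to hydroquinone monoethers. No stereocentre remains, since the carbinol carbon of 8 and 9 is racemic and is flattened in the ring opening. The step needs 1,2-addition at the squarate carbonyl group (secured by −78 °C), outward rotation of the methoxy group (secured by its donor character) and retention of the Z geometry of 7. The regiochemistry is fixed by connectivity, because the four squarate carbons become B3–B6 with their oxygens, the ketene oxygen becomes the only free hydroxyl group (B6–OH), and the aryloxy carbon of the vinyl ether becomes B1.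

Step 4
Reactants: 11 2,3-diethoxy-4-methoxy-6-(2,4,6-trimethoxyphenoxy)phenol; 4 2-{4-[(Z)-2-bromoethenyloxy]-3,5-dimethoxyphenyl}-4,4,5,5-tetramethyl-1,3,2-dioxaborolane
Product: 12 2-{4-[(Z)-2-bromoethenyloxy]-3,5-dimethoxyphenoxy}-3,4-diethoxy-5-methoxy-1-(2,4,6-trimethoxyphenoxy)benzene (rings A–C)
Conditions: 4 (2 equiv), Cu(OAc)2 (0.5 equiv, divalent copper regenerated by O2), pyridine (5 equiv), B(OH)3 (2 equiv, additive), 4 Å MS, MeCN, dry air, 60 °C
Reagents that add atoms: none
Why: Chan–Lam oxidative C–O coupling, in which the aryl group passes from boron to divalent copper and the aryl copper phenoxide, once oxidised to trivalent copper, eliminates the diaryl ether; the temperature is far below that at which copper attacks a vinyl C–Br bond, the boric acid additive offsets the low reactivity of the pinacol ester, and phenol 11 has no free ortho or para position for oxidative phenol coupling.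

Step 5
Reactants: 12 2-{4-[(Z)-2-bromoethenyloxy]-3,5-dimethoxyphenoxy}-3,4-diethoxy-5-methoxy-1-(2,4,6-trimethoxyphenoxy)benzene; 6 diethyl squarate
Product: 17 2,3-diethoxy-6-{4-[2,3-diethoxy-4-methoxy-6-(2,4,6-trimethoxyphenoxy)phenoxy]-2,6-dimethoxyphenoxy}-4-methoxyphenol (rings A–D), via vinyllithium 13 (not isolated), via lithium alkoxide 14 (not isolated), via cyclobutenone 15 (not isolated), via dienylketene 16 (not isolated)
Conditions: t-BuLi (2.05 equiv), THF/Et2O, −78 °C; cannulated into 6 (1.2 equiv), −78 °C; MeOTf (1.5 equiv), −78 to 0 °C; aq. NaHCO3 work-up; crude 15 in degassed p-xylene, 135 °C, Ar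
Reagents that add atoms: methyl trifluoromethanesulfonate (MeOTf), COS(=O)(=O)C(F)(F)F
Why: The Moore rearrangement sequence of step 3, repeated to build ring D on the ring C oxygen (bonds D2–D3 and D6–D1); exchange at the vinyl bromide should be much faster at −78 °C than lithiation of the aryl ether C–H bonds, and the transient racemic carbinol centre of 14 and 15 is lost in the ring opening.

Step 6
Reactants: 1 2,6-dimethoxy-4-(4,4,5,5-tetramethyl-1,3,2-dioxaborolan-2-yl)phenol; 18 (3,4,5-trimethoxyphenyl)boronic acid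
Product: 19 2-[3,5-dimethoxy-4-(3,4,5-trimethoxyphenoxy)phenyl]-4,4,5,5-tetramethyl-1,3,2-dioxaborolane (rings E–F)
Conditions: 18 (2 equiv), Cu(OAc)2 (0.5 equiv, divalent copper regenerated by O2), pyridine (5 equiv), 4 Å MS, CH2Cl2, dry air, rt
Reagents that add atoms: none
Why: Chan–Lam O-arylation that relies on the known reactivity gap between boron partners: at room temperature without additive the free boronic acid 18 transfers its aryl group, while the pinacol boronate of 1 and 19 is a poor partner; the para position of phenol 1 is blocked by boron, so oxidative phenol coupling cannot occur.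

Step 7
Reactants: 17 2,3-diethoxy-6-{4-[2,3-diethoxy-4-methoxy-6-(2,4,6-trimethoxyphenoxy)phenoxy]-2,6-dimethoxyphenoxy}-4-methoxyphenol; 19 2-[3,5-dimethoxy-4-(3,4,5-trimethoxyphenoxy)phenyl]-4,4,5,5-tetramethyl-1,3,2-dioxaborolane
Product: 20 tetraethyl dodecamethyl ether of the target (B4, B5, D4 and D5 as OEt, the other twelve OH as OMe)
Conditions: 19 (2 equiv), Cu(OAc)2 (0.5 equiv, divalent copper regenerated by O2), pyridine (5 equiv), B(OH)3 (2 equiv, additive), 4 Å MS, MeCN, dry air, 60 °C
Reagents that add atoms: none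
Why: A second Chan–Lam coupling of the same kind as step 4; the D6 hydroxyl group of 17 has the same surroundings as the B6 hydroxyl group of 11, and neither partner carries another reactive group.

Step 8
Reactants: 20 tetraethyl dodecamethyl ether of the target
Product: 22 CNP0218077.0, via hexadecakis(dibromoboryl) ether 21 (not isolated)
Conditions: BBr3 (1 M in CH2Cl2, 50 equiv), CH2Cl2, −78 °C to rt, 36 h, Ar; MeOH then H2O, 0 °C; Sephadex LH-20 (degassed MeOH)
Reagents that add atoms: none
Why: Lewis-acid ether cleavage, in which BBr3 binds each alkoxy oxygen and bromide attacks the methyl or ethyl carbon (SN2), so only the sixteen O–alkyl bonds should break; the diaryl ether bonds offer no sp3 carbon and survive, and hydrolysis of the borates gives the achiral hexadecaphenol.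

**Compound list**
1 | 2,6-dimethoxy-4-(4,4,5,5-tetramethyl-1,3,2-dioxaborolan-2-yl)phenol (source of rings A, C and E) | COc1cc(B2OC(C)(C)C(C)(C)O2)cc(OC)c1O | starting material
2 | 1,2-dibromoethene, mixture of E and Z | BrC=CBr | starting material
3 | bromoethyne, not isolated | BrC#C | intermediate
4 | 2-{4-[(Z)-2-bromoethenyloxy]-3,5-dimethoxyphenyl}-4,4,5,5-tetramethyl-1,3,2-dioxaborolane | COc1cc(B2OC(C)(C)C(C)(C)O2)cc(OC)c1O/C=C\Br | intermediate
5 | 2-[(Z)-2-bromoethenyloxy]-1,3,5-trimethoxybenzene (ring A) | COc1cc(OC)c(O/C=C\Br)c(OC)c1 | intermediate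
6 | diethyl squarate (3,4-diethoxycyclobut-3-ene-1,2-dione) | CCOC1=C(OCC)C(=O)C1=O | starting material
7 | [(Z)-2-(2,4,6-trimethoxyphenoxy)ethenyl]lithium, not isolated | [Li]/C=C\Oc1c(OC)cc(OC)cc1OC | intermediate
8 | lithium 2,3-diethoxy-4-oxo-1-[(Z)-2-(2,4,6-trimethoxyphenoxy)ethenyl]cyclobut-2-en-1-olate, racemic, not isolated | [Li+].[O-]C1(/C=C\Oc2c(OC)cc(OC)cc2OC)C(OCC)=C(OCC)C1=O | intermediate
9 | 2,3-diethoxy-4-methoxy-4-[(Z)-2-(2,4,6-trimethoxyphenoxy)ethenyl]cyclobut-2-en-1-one, racemic, not isolated | COC1(/C=C\Oc2c(OC)cc(OC)cc2OC)C(OCC)=C(OCC)C1=O | intermediate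
10 | (3Z,5Z)-2,3-diethoxy-4-methoxy-6-(2,4,6-trimethoxyphenoxy)hexa-1,3,5-trien-1-one, not isolated | O=C=C(OCC)/C(OCC)=C(OC)\C=C/Oc1c(OC)cc(OC)cc1OC | intermediate
11 | 2,3-diethoxy-4-methoxy-6-(2,4,6-trimethoxyphenoxy)phenol (rings A–B) | Oc1c(OCC)c(OCC)c(OC)cc1Oc1c(OC)cc(OC)cc1OC | intermediate
12 | 2-{4-[(Z)-2-bromoethenyloxy]-3,5-dimethoxyphenoxy}-3,4-diethoxy-5-methoxy-1-(2,4,6-trimethoxyphenoxy)benzene (rings A–C) | Br/C=C\Oc1c(OC)cc(Oc2c(OCC)c(OCC)c(OC)cc2Oc2c(OC)cc(OC)cc2OC)cc1OC | intermediate
13 | [(Z)-2-{4-[2,3-diethoxy-4-methoxy-6-(2,4,6-trimethoxyphenoxy)phenoxy]-2,6-dimethoxyphenoxy}ethenyl]lithium, not isolated | [Li]/C=C\Oc1c(OC)cc(Oc2c(OCC)c(OCC)c(OC)cc2Oc2c(OC)cc(OC)cc2OC)cc1OC | intermediate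
14 | lithium 2,3-diethoxy-4-oxo-1-[(Z)-2-{4-[2,3-diethoxy-4-methoxy-6-(2,4,6-trimethoxyphenoxy)phenoxy]-2,6-dimethoxyphenoxy}ethenyl]cyclobut-2-en-1-olate, racemic, not isolated | [Li+].[O-]C1(/C=C\Oc2c(OC)cc(Oc3c(OCC)c(OCC)c(OC)cc3Oc3c(OC)cc(OC)cc3OC)cc2OC)C(OCC)=C(OCC)C1=O | intermediate
15 | 2,3-diethoxy-4-methoxy-4-[(Z)-2-{4-[2,3-diethoxy-4-methoxy-6-(2,4,6-trimethoxyphenoxy)phenoxy]-2,6-dimethoxyphenoxy}ethenyl]cyclobut-2-en-1-one, racemic, not isolated | COC1(/C=C\Oc2c(OC)cc(Oc3c(OCC)c(OCC)c(OC)cc3Oc3c(OC)cc(OC)cc3OC)cc2OC)C(OCC)=C(OCC)C1=O | intermediate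
16 | (3Z,5Z)-2,3-diethoxy-4-methoxy-6-{4-[2,3-diethoxy-4-methoxy-6-(2,4,6-trimethoxyphenoxy)phenoxy]-2,6-dimethoxyphenoxy}hexa-1,3,5-trien-1-one, not isolated | O=C=C(OCC)/C(OCC)=C(OC)\C=C/Oc1c(OC)cc(Oc2c(OCC)c(OCC)c(OC)cc2Oc2c(OC)cc(OC)cc2OC)cc1OC | intermediate
17 | 2,3-diethoxy-6-{4-[2,3-diethoxy-4-methoxy-6-(2,4,6-trimethoxyphenoxy)phenoxy]-2,6-dimethoxyphenoxy}-4-methoxyphenol (rings A–D) | Oc1c(OCC)c(OCC)c(OC)cc1Oc1c(OC)cc(Oc2c(OCC)c(OCC)c(OC)cc2Oc2c(OC)cc(OC)cc2OC)cc1OC | intermediate
18 | (3,4,5-trimethoxyphenyl)boronic acid (ring F) | COc1cc(B(O)O)cc(OC)c1OC | starting material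
19 | 2-[3,5-dimethoxy-4-(3,4,5-trimethoxyphenoxy)phenyl]-4,4,5,5-tetramethyl-1,3,2-dioxaborolane (rings E–F) | COc1cc(B2OC(C)(C)C(C)(C)O2)cc(OC)c1Oc1cc(OC)c(OC)c(OC)c1 | intermediate
20 | tetraethyl dodecamethyl ether of the target (B4, B5, D4, D5 as OEt; all other OH as OMe) | COc1cc(OC)c(Oc2cc(OC)c(OCC)c(OCC)c2Oc2cc(OC)c(Oc3cc(OC)c(OCC)c(OCC)c3Oc3cc(OC)c(Oc4cc(OC)c(OC)c(OC)c4)c(OC)c3)c(OC)c2)c(OC)c1 | intermediate
21 | hexadecakis(dibromoboryl) ether of the target (every OH as O–BBr2, drawn in its simplest form), not isolated | BrB(Br)Oc1cc(OB(Br)Br)c(Oc2cc(OB(Br)Br)c(OB(Br)Br)c(OB(Br)Br)c2Oc2cc(OB(Br)Br)c(Oc3cc(OB(Br)Br)c(OB(Br)Br)c(OB(Br)Br)c3Oc3cc(OB(Br)Br)c(Oc4cc(OB(Br)Br)c(OB(Br)Br)c(OB(Br)Br)c4)c(OB(Br)Br)c3)c(OB(Br)Br)c2)c(OB(Br)Br)c1 | intermediate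
22 | CNP0218077.0: linear hexamer; ring A 2,4,6-trihydroxyphenoxy, rings B and D 3,4,5-trihydroxy-1,2-phenylenedioxy, rings C and E 2,6-dihydroxy-1,4-phenylenedioxy, ring F 3,4,5-trihydroxyphenyl; achiral | Oc1cc(O)c(Oc2cc(O)c(O)c(O)c2Oc2cc(O)c(Oc3cc(O)c(O)c(O)c3Oc3cc(O)c(Oc4cc(O)c(O)c(O)c4)c(O)c3)c(O)c2)c(O)c1 | target

**Step count and risks**
Total: 8 steps. Longest linear sequence: 7 steps (steps 1, 2, 3, 4, 5, 7, 8).

Steps most likely to fail:

1. Step 3 (the same operation recurs in step 5). The (Z)-2-aryloxyvinyllithium may lose lithium aryloxide or be protonated before it adds to the squarate, so that too little cyclobutenone reaches the thermolysis. The fallback sets out from 5 and replaces the vinyl anion by an acetylide, which has no β-leaving group. LDA (2.2 equiv, THF, −78 to −40 °C) would eliminate HBr in an anti sense from the Z bromide to give 2-(ethynyloxy)-1,3,5-trimethoxybenzene F1 and deprotonate it in the same flask to [(2,4,6-trimethoxyphenoxy)ethynyl]lithium F2. Addition to 6 at −78 °C would give the lithium alkynylcyclobutenolate F3, and O-methylation with MeOTf the alkynyl cyclobutenone F4. Semi-hydrogenation (H2, Pd/CaCO3 poisoned with Pb(OAc)2, quinoline, EtOAc) would give the Z alkene by syn addition and so return to the route at 9, which is heated to 11 as before.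

2. Step 4. Aryl transfer and C–O bond formation at the doubly flanked phenoxide of 11 may be slower than the oxidative consumption of boronate 4, or copper may engage the vinyl C–Br bond. The fallback sets out from 11 and moves the bromovinyl group behind the coupling. Benzylation of commercial 4-bromo-2,6-dimethoxyphenol (BnBr, K2CO3, DMF) would give 2-(benzyloxy)-5-bromo-1,3-dimethoxybenzene F5. Ullmann coupling of 11 with it under argon (CuI, picolinic acid, K3PO4, DMSO, 90 °C), a process of monovalent copper that needs no oxidant, would give the benzyl ether of rings A–C F6. Hydrogenolysis (H2, Pd/C, EtOAc) would free the ring C phenol F7, and its addition to bromoethyne 3, generated as in step 1 (2, Cs2CO3, DMF, 60 °C), would return to the route at 12.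

3. Step 7. The same slow coupling may occur, now on the four-ring phenol 17 and with the largest boronate. The fallback sets out from 17 and 18. Chan–Lam coupling of commercial 4-bromo-2,6-dimethoxyphenol with 18 (conditions of step 6) would give the rings E–F bromide 5-bromo-1,3-dimethoxy-2-(3,4,5-trimethoxyphenoxy)benzene F8. Ullmann coupling of 17 with it (CuI, picolinic acid, K3PO4, DMSO, 100 °C, Ar) would return to the route at 20.

**Further compounds**
F1 | step 3 | 2-(ethynyloxy)-1,3,5-trimethoxybenzene | COc1cc(OC)c(OC#C)c(OC)c1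
F2 | step 3 | [(2,4,6-trimethoxyphenoxy)ethynyl]lithium | [Li]C#COc1c(OC)cc(OC)cc1OC
F3 | step 3 | lithium 2,3-diethoxy-4-oxo-1-[(2,4,6-trimethoxyphenoxy)ethynyl]cyclobut-2-en-1-olate, racemic | [Li+].[O-]C1(C#COc2c(OC)cc(OC)cc2OC)C(OCC)=C(OCC)C1=O
F4 | step 3 | 2,3-diethoxy-4-methoxy-4-[(2,4,6-trimethoxyphenoxy)ethynyl]cyclobut-2-en-1-one, racemic | COC1(C#COc2c(OC)cc(OC)cc2OC)C(OCC)=C(OCC)C1=O
F5 | step 4 | 2-(benzyloxy)-5-bromo-1,3-dimethoxybenzene | COc1cc(Br)cc(OC)c1OCc1ccccc1
F6 | step 4 | 2-[4-(benzyloxy)-3,5-dimethoxyphenoxy]-3,4-diethoxy-5-methoxy-1-(2,4,6-trimethoxyphenoxy)benzene | COc1cc(Oc2c(OCC)c(OCC)c(OC)cc2Oc2c(OC)cc(OC)cc2OC)cc(OC)c1OCc1ccccc1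
F7 | step 4 | 4-[2,3-diethoxy-4-methoxy-6-(2,4,6-trimethoxyphenoxy)phenoxy]-2,6-dimethoxyphenol | COc1cc(Oc2c(OCC)c(OCC)c(OC)cc2Oc2c(OC)cc(OC)cc2OC)cc(OC)c1O
F8 | step 7 | 5-bromo-1,3-dimethoxy-2-(3,4,5-trimethoxyphenoxy)benzene | COc1cc(Br)cc(OC)c1Oc1cc(OC)c(OC)c(OC)c1
A1 | direct plan | 6-fluoro-2,3,4-trimethoxybenzaldehyde | O=Cc1c(F)cc(OC)c(OC)c1OC
A2 | direct plan | 2,3,4-trimethoxy-6-(2,4,6-trimethoxyphenoxy)benzaldehyde | O=Cc1c(Oc2c(OC)cc(OC)cc2OC)cc(OC)c(OC)c1OC
A3 | direct plan | 2,3,4-trimethoxy-6-(2,4,6-trimethoxyphenoxy)phenol | Oc1c(Oc2c(OC)cc(OC)cc2OC)cc(OC)c(OC)c1OC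
A4 | direct plan | hexadecamethyl ether of the target | COc1cc(OC)c(Oc2cc(OC)c(OC)c(OC)c2Oc2cc(OC)c(Oc3cc(OC)c(OC)c(OC)c3Oc3cc(OC)c(Oc4cc(OC)c(OC)c(OC)c4)c(OC)c3)c(OC)c2)c(OC)c1
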